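**Plan**
- Retrosynthetic cuts, last to first: the butenolide O–C6 bond and the oxirane O–C5 bond (both from one C5=C6 alkene); that alkene from a δ-lactone C12–O–C5 by vinylogous β-elimination; C7–C8 (Ni/Cr ring closure); C5–C6 (vinylogous Mukaiyama aldol); C1–C10 (crotylboration).
- Enabling feature: the oxygens on three contiguous carbons, C4 and C5 of the oxirane and C6 of the butenolide (O, C12, C11, C7, C6). This is the pattern left by anti addition of a carboxylate and a halonium ion across C5=C6 of a (2Z,4E)-dienoic acid that carries a tertiary alcohol at C4.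
- Forward order: (R)-linalool gives C1–C5 with the C4 carbinol; crotylation adds C8–C10; a dihydropyranone template locks C12 cis to C6, serves as enol triflate and masks the acid; the 10-membered ring closes at C7–C8; the template is opened to the dienoic acid; the butenolide and oxirane form together; the two acylation-state changes finish the route.
- Stereochemistry: C4 from (R)-linalool (its oxygen becomes the oxirane oxygen); C1 and C10 from (Z)-crotyl-B(Ipc)2; C8 in the ring closure; C5 and C6 from the key step under control of the C4 carbinol.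

Key step: step 15

Remarks. Names use germacrane numbering (ring C1–C10, C11–C13 on C7, C14 on C10, C15 on C4). The lactone carbinol C5 of the δ-lactone intermediates forms as an epimer mixture and is erased in step 14, so their SMILES leave C5 open. The Ni/Cr ring closure is assumed to give the 8S carbinol; a fallback covers the other outcome.

**Step 1**
Reactants: 1 (R)-(−)-linalool
Product: 2 (5R)-5-ethenyl-5-methyloxolan-2-ol (lactol, both anomers; ring form of (4R)-4-hydroxy-4-methylhex-5-enal)
Conditions: O3 (1 equiv, Sudan red 7B end-point), CH2Cl2/MeOH, −78 °C; Me2S, −78 °C to rt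
Reagents that add atoms: ozone, [O-][O+]=O
Why: Chemoselective ozonolysis, since the electron-rich trisubstituted alkene reacts far faster than the vinyl group, so one equivalent should cleave only the isopropylidene unit and the hydroxy aldehyde closes to the lactol with the future C4 centre untouched.

**Step 2**
Reactants: 2 (5R)-5-ethenyl-5-methyloxolan-2-ol
Product: 3 (3S,4S,7R)-3,7-dimethylnona-1,8-diene-4,7-diol
Conditions: (Z)-crotyl-B(Ipc)2 from (+)-Ipc2BOMe [(−)-α-pinene series], THF/Et2O, −78 to −40 °C; then NaOH, H2O2, 0 °C to rt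
Reagents that add atoms: (Z)-crotyldiisopinocampheylborane, C/C=C\CB([C@H]1C[C@H]2C[C@@H]([C@@H]1C)C2(C)C)[C@H]1C[C@H]2C[C@@H]([C@@H]1C)C2(C)C
Why: Brown asymmetric (Z)-crotylboration of the open hydroxy-aldehyde tautomer, in which the closed chair transition state gives the syn C1–OH/C10–Me pair and the Ipc ligands of this series direct attack to the Re face, setting C1 (S) and C10 (S) by reagent control.

**Step 3**
Reactants: 3 (3S,4S,7R)-3,7-dimethylnona-1,8-diene-4,7-diol
Product: 4 (3S,4S,7R)-7-hydroxy-3,7-dimethylnona-1,8-dien-4-yl acetate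
Conditions: Ac2O, Et3N, DMAP (cat.), CH2Cl2, 0 °C
Reagents that add atoms: acetic anhydride, CC(=O)OC(C)=O
Why: DMAP-catalysed acylation distinguishes the secondary C1 carbinol from the hindered tertiary C4 alcohol, so the C1 acetate of the target is installed early.

**Step 4**
Reactants: 4 (3S,4S,7R)-7-hydroxy-3,7-dimethylnona-1,8-dien-4-yl acetate
Product: 5 (3S,4S,7R)-1,7-dihydroxy-3,7-dimethylnon-8-en-4-yl acetate
Conditions: 9-BBN, THF, 0 °C to rt; NaBO3·4H2O, H2O, rt
Reagents that add atoms: sodium perborate, [Na+].[Na+].O[B-]1(O)OO[B-](O)(O)OO1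
Why: Anti-Markovnikov hydroboration–oxidation, in which the bulky borane should prefer the vinyl group next to the tertiary C10–H carbon over the vinyl group on the fully substituted, oxygen-bearing C4 (slower for steric and inductive reasons), and perborate oxidises the C–B bond without touching the acetate.

**Step 5**
Reactants: 5 (3S,4S,7R)-1,7-dihydroxy-3,7-dimethylnon-8-en-4-yl acetate
Product: 6 (3S,4S,7R)-7-hydroxy-3,7-dimethyl-1-(triethylsilyloxy)non-8-en-4-yl acetate
Conditions: Et3SiCl, imidazole, CH2Cl2, 0 °C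
Reagents that add atoms: chlorotriethylsilane, CC[Si](Cl)(CC)CC
Why: Silylation of the primary alcohol only (the tertiary C4–OH is inert here), giving a primary triethylsilyl ether that step 12 can oxidise directly.

**Step 6**
Reactants: 6 (3S,4S,7R)-7-hydroxy-3,7-dimethyl-1-(triethylsilyloxy)non-8-en-4-yl acetate
Product: 7 (3S,4S,7R)-7-hydroxy-3,7-dimethyl-8-oxo-1-(triethylsilyloxy)octan-4-yl acetate
Conditions: O3, CH2Cl2, −78 °C; PPh3, −78 °C to rt
Reagents that add atoms: ozone, [O-][O+]=O
Why: Ozonolysis of the only remaining alkene with reductive work-up turns C5 into the aldehyde needed for chain extension, leaving C4 as a tertiary α-hydroxy centre.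

**Step 7**
Reactants: 8 tert-butyl acrylate; 9 4-methoxybenzyl alcohol
Product: 10 tert-butyl 3-[(4-methoxybenzyl)oxy]propanoate
Conditions: NaH (cat.), THF, 0 °C to rt
Reagents that add atoms: none
Why: Base-catalysed oxa-Michael addition of the benzylic alcohol to the acrylate, a standard route to 3-alkoxypropanoates.

**Step 8**
Reactants: 10 tert-butyl 3-[(4-methoxybenzyl)oxy]propanoate
Product: 11 tert-butyl 2-{[(4-methoxybenzyl)oxy]methyl}-3-oxobutanoate (racemic)
Conditions: LiN(iPr)2, THF, −78 °C; N-methoxy-N-methylacetamide, −78 °C; 1 M HCl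
Reagents that add atoms: N-methoxy-N-methylacetamide, CC(=O)N(C)OC
Why: Claisen-type C-acylation of the ester lithium enolate with a Weinreb amide at −78 °C, where the tetrahedral adduct survives until work-up and β-loss of the alkoxide is slow; the new stereocentre (C11) is of no consequence.

**Step 9**
Reactants: 11 tert-butyl 2-{[(4-methoxybenzyl)oxy]methyl}-3-oxobutanoate
Product: 12 1-tert-butoxy-2-{[(4-methoxybenzyl)oxy]methyl}-1,3-bis(trimethylsilyloxy)buta-1,3-diene
Conditions: Me3SiOTf, Et3N, Et2O, 0 °C
Reagents that add atoms: trimethylsilyl trifluoromethanesulfonate, C[Si](C)(C)OS(=O)(=O)C(F)(F)F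
Why: Double O-silylation of the β-keto ester gives the 1,3-bis(silyloxy)diene, a neutral γ-nucleophile that avoids a dianion prone to β-alkoxide loss.

**Step 10**
Reactants: 7 (3S,4S,7R)-7-hydroxy-3,7-dimethyl-8-oxo-1-(triethylsilyloxy)octan-4-yl acetate; 12 bis(silyloxy)diene
Product: 14 (3S,4S,7R)-7-hydroxy-7-[4-hydroxy-5-{[(4-methoxybenzyl)oxy]methyl}-6-oxo-3,6-dihydro-2H-pyran-2-yl]-3-methyl-1-(triethylsilyloxy)octan-4-yl acetate (δ-lactone C12–O–C5; C5 epimers), via hydroxy keto ester 13 (not isolated)
Conditions: BF3·OEt2, CH2Cl2, −78 °C; aq. NaHCO3, then citric acid, THF/H2O; PhMe, 110 °C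
Reagents that add atoms: none
Why: Vinylogous Mukaiyama aldol addition of the diene terminus (future C6) to aldehyde C5, then thermal loss of tert-butanol from the β-keto ester gives an acylketene that should be trapped by the new C5 hydroxyl (six-membered ring) rather than the tertiary C4–OH; the C5 stereocentre forms without control and is erased in step 14.

**Step 11**
Reactants: 14 hydroxypyranone
Product: 15 (3S,4S,7R)-7-hydroxy-7-[5-{[(4-methoxybenzyl)oxy]methyl}-6-oxo-4-(trifluoromethanesulfonyloxy)-3,6-dihydro-2H-pyran-2-yl]-3-methyl-1-(triethylsilyloxy)octan-4-yl acetate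
Conditions: PhNTf2, Et3N, DMAP (cat.), CH2Cl2, 0 °C to rt
Reagents that add atoms: N-phenylbis(trifluoromethanesulfonimide), O=S(=O)(N(c1ccccc1)S(=O)(=O)C(F)(F)F)C(F)(F)F
Why: O-sulfonylation of the acidic vinylogous acid (the tertiary alcohol does not compete); because both alkene carbons lie in the six-membered lactone, the triflate on C7 is locked trans to C12 and cis to C13, which fixes the geometry of the later tetrasubstituted C7=C11 bond.

**Step 12**
Reactants: 15 enol triflate
Product: 16 (3S,4S,7R)-7-hydroxy-7-[5-{[(4-methoxybenzyl)oxy]methyl}-6-oxo-4-(trifluoromethanesulfonyloxy)-3,6-dihydro-2H-pyran-2-yl]-3-methyl-1-oxooctan-4-yl acetate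
Conditions: (COCl)2, DMSO, CH2Cl2, −78 to −30 °C; Et3N, −78 to 0 °C
Reagents that add atoms: none
Why: Swern conditions convert a primary triethylsilyl ether directly into the aldehyde (silyl transfer to chloride, then the usual alkoxysulfonium ylide collapse), leaving the tertiary alcohol, acetate and enol triflate intact.

**Step 13**
Reactants: 16 triflate aldehyde
Product: 17 (1S,4R,8S,10S)-1-acetoxy-4,8-dihydroxy-13-[(4-methoxybenzyl)oxy]germacr-7(11)-en-12,5-olide (10-membered ring bridged by the δ-lactone; C5 epimers)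
Conditions: CrCl2 (excess), NiCl2 (cat.), DMSO/THF, rt, slow addition to high dilution
Reagents that add atoms: none
Why: Intramolecular Nozaki–Hiyama–Kishi reaction, in which nickel inserts into the enol triflate, the vinyl group passes to chromium and adds to the aldehyde to close the 10-membered carbocycle at C7–C8; the new C8 carbinol (needed: S) is set by the bridged transition state, and it cannot translactonise because it is trans to the lactone carbonyl.

**Step 14**
Reactants: 17 bridged δ-lactone
Product: 18 (1S,4R,8S,10S,5E)-1-acetoxy-4,8-dihydroxy-13-[(4-methoxybenzyl)oxy]germacra-5,7(11)-dien-12-oic acid (CO2H cis to C6)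
Conditions: KN(SiMe3)2, THF, −78 to −40 °C; pH 4 phosphate buffer
Reagents that add atoms: none
Why: Vinylogous E1cB ring opening of the 5,6-dihydropyran-2-one, in which γ-deprotonation at C6 (C8–H is switched off by the adjacent alkoxide) expels the carboxylate from C5 to give the (2Z,4E)-dienoic acid; the C7=C11 geometry is inherited from the lactone ring and C5=C6 should form E by outward rotation of C4.

**Step 15**
Reactants: 18 macrocyclic dienoic acid
Product: 20 (1S,4R,5R,6S,8S,10S)-1-acetoxy-4,5-epoxy-8-hydroxy-13-[(4-methoxybenzyl)oxy]germacr-7(11)-en-12,6-olide, via bromolactone 19 (not isolated)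
Conditions: NBS, THF, −40 to 0 °C; then Ag2O, 4 Å MS, rt, dark
Reagents that add atoms: none
Why: NBS transfers Br+ to the C5=C6 bond and the C12 carboxyl oxygen opens the bromonium ion at C6 from the opposite face, closing the butenolide (O, C12, C11, C7, C6) by a 5-exo ring closure; Ag2O then assists loss of bromide from C5 while the C4 hydroxyl attacks C5 from the rear in a 3-exo-tet closure to the oxirane. The closest known reaction types are the halolactonization of (2Z)-2,4-dienoic and γ,δ-unsaturated acids and the halohydrin-to-epoxide closure. C6 is set by anti addition across the E double bond and C5 by that anti addition followed by inversion, so the two new C–O bonds end up syn, which is the 5R,6S pattern next to the retained 4R centre. Face selectivity is the critical requirement: in the hydroxyl-in-plane (inside-alkoxy) rotamer of the C4 carbinol the ring methylene C3 stands perpendicular to the alkene and Br+ should enter anti to it, which is the face that lets the C4 oxygen, after rotation about C4–C5, displace bromide to the trans-disposed oxirane. Attack at C6 rather than C5 should follow from the neopentyl, oxygen-deactivated character of C5 and the reach of the cis carboxyl group, and no other electron-rich alkene or free primary alcohol is present. Silver-assisted closure is chosen over amine or carbonate bases to avoid E1cB loss of HBr through the acidic γ-hydrogen at C6.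

**Step 16**
Reactants: 20 epoxy butenolide alcohol
Product: 21 (1S,4R,5R,6S,8S,10S)-1-acetoxy-4,5-epoxy-8-(methacryloyloxy)-13-[(4-methoxybenzyl)oxy]germacr-7(11)-en-12,6-olide
Conditions: methacrylic anhydride, Et3N, DMAP (cat.), CH2Cl2, 0 °C to rt
Reagents that add atoms: methacrylic anhydride, C=C(C)C(=O)OC(=O)C(C)=C
Why: DMAP-catalysed acylation of the only free hydroxyl (allylic C8–OH) under mild base that should not enolise the butenolide or open the oxirane.

**Step 17**
Reactants: 21 13-O-(4-methoxybenzyl) glaucolide L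
Product: 22 glaucolide L
Conditions: DDQ, CH2Cl2/pH 7 buffer, 0 °C
Reagents that add atoms: none
Why: Oxidative cleavage of the 4-methoxybenzyl ether by DDQ (benzylic hydride abstraction, then hydrolysis of the oxocarbenium ion) under buffered conditions that spare the oxirane, both esters and the butenolide, releasing the C13 alcohol.

**Compound list**
1 | (R)-(−)-linalool, (3R)-3,7-dimethylocta-1,6-dien-3-ol | CC(C)=CCC[C@@](C=C)(C)O | starting material
2 | (5R)-5-ethenyl-5-methyloxolan-2-ol (anomer mixture) | OC1CC[C@@](C=C)(C)O1 | intermediate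
3 | (3S,4S,7R)-3,7-dimethylnona-1,8-diene-4,7-diol | C=C[C@H](C)[C@@H](O)CC[C@@](C=C)(C)O | intermediate
4 | (3S,4S,7R)-7-hydroxy-3,7-dimethylnona-1,8-dien-4-yl acetate | C=C[C@H](C)[C@@H](OC(C)=O)CC[C@@](C=C)(C)O | intermediate
5 | (3S,4S,7R)-1,7-dihydroxy-3,7-dimethylnon-8-en-4-yl acetate | OCC[C@H](C)[C@@H](OC(C)=O)CC[C@@](C=C)(C)O | intermediate
6 | (3S,4S,7R)-7-hydroxy-3,7-dimethyl-1-(triethylsilyloxy)non-8-en-4-yl acetate | CC[Si](CC)(CC)OCC[C@H](C)[C@@H](OC(C)=O)CC[C@@](C=C)(C)O | intermediate
7 | (3S,4S,7R)-7-hydroxy-3,7-dimethyl-8-oxo-1-(triethylsilyloxy)octan-4-yl acetate | CC[Si](CC)(CC)OCC[C@H](C)[C@@H](OC(C)=O)CC[C@@](C=O)(C)O | intermediate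
8 | tert-butyl acrylate | C=CC(=O)OC(C)(C)C | starting material
9 | 4-methoxybenzyl alcohol | COc1ccc(CO)cc1 | starting material
10 | tert-butyl 3-[(4-methoxybenzyl)oxy]propanoate | COc1ccc(COCCC(=O)OC(C)(C)C)cc1 | intermediate
11 | tert-butyl 2-{[(4-methoxybenzyl)oxy]methyl}-3-oxobutanoate (racemic) | CC(=O)C(COCc1ccc(OC)cc1)C(=O)OC(C)(C)C | intermediate
12 | 1-tert-butoxy-2-{[(4-methoxybenzyl)oxy]methyl}-1,3-bis(trimethylsilyloxy)buta-1,3-diene | C=C(O[Si](C)(C)C)C(COCc1ccc(OC)cc1)=C(OC(C)(C)C)O[Si](C)(C)C | intermediate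
13 | tert-butyl (6R,9S,10S)-9-acetoxy-5,6-dihydroxy-2-{[(4-methoxybenzyl)oxy]methyl}-6,10-dimethyl-3-oxo-12-(triethylsilyloxy)dodecanoate (C2 and C5 epimers) | CC[Si](CC)(CC)OCC[C@H](C)[C@@H](OC(C)=O)CC[C@@](C(O)CC(=O)C(COCc1ccc(OC)cc1)C(=O)OC(C)(C)C)(C)O | intermediate (not isolated)
14 | (3S,4S,7R)-7-hydroxy-7-[4-hydroxy-5-{[(4-methoxybenzyl)oxy]methyl}-6-oxo-3,6-dihydro-2H-pyran-2-yl]-3-methyl-1-(triethylsilyloxy)octan-4-yl acetate (C5 epimers) | CC[Si](CC)(CC)OCC[C@H](C)[C@@H](OC(C)=O)CC[C@@](C1CC(O)=C(COCc2ccc(OC)cc2)C(=O)O1)(C)O | intermediate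
15 | enol triflate of 14 at the pyranone 4-oxygen (C7–OTf) | CC[Si](CC)(CC)OCC[C@H](C)[C@@H](OC(C)=O)CC[C@@](C1CC(OS(=O)(=O)C(F)(F)F)=C(COCc2ccc(OC)cc2)C(=O)O1)(C)O | intermediate
16 | C8 aldehyde of 15 (1-oxo in place of 1-silyloxy) | O=CC[C@H](C)[C@@H](OC(C)=O)CC[C@@](C1CC(OS(=O)(=O)C(F)(F)F)=C(COCc2ccc(OC)cc2)C(=O)O1)(C)O | intermediate
17 | (1S,4R,8S,10S)-1-acetoxy-4,8-dihydroxy-13-[(4-methoxybenzyl)oxy]germacr-7(11)-en-12,5-olide (C5 epimers) | O[C@H]1C[C@H](C)[C@@H](OC(C)=O)CC[C@@](C)(O)C2CC1=C(COCc1ccc(OC)cc1)C(=O)O2 | intermediate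
18 | (1S,4R,8S,10S,5E)-1-acetoxy-4,8-dihydroxy-13-[(4-methoxybenzyl)oxy]germacra-5,7(11)-dien-12-oic acid (CO2H cis to C6) | O[C@H]1C[C@H](C)[C@@H](OC(C)=O)CC[C@@](C)(O)/C=C/C1=C(/COCc1ccc(OC)cc1)C(=O)O | intermediate
19 | (1S,4R,5S,6S,8S,10S)-1-acetoxy-5-bromo-4,8-dihydroxy-13-[(4-methoxybenzyl)oxy]germacr-7(11)-en-12,6-olide | O[C@H]1C[C@H](C)[C@@H](OC(C)=O)CC[C@@](C)(O)[C@@H](Br)[C@H]2OC(=O)C(COCc3ccc(OC)cc3)=C12 | intermediate (not isolated)
20 | (1S,4R,5R,6S,8S,10S)-1-acetoxy-4,5-epoxy-8-hydroxy-13-[(4-methoxybenzyl)oxy]germacr-7(11)-en-12,6-olide | O[C@H]1C[C@H](C)[C@@H](OC(C)=O)CC[C@@]2(C)O[C@@H]2[C@H]2OC(=O)C(COCc3ccc(OC)cc3)=C12 | intermediate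
21 | 13-O-(4-methoxybenzyl) glaucolide L (8-methacrylate of 20) | C=C(C)C(=O)O[C@H]1C[C@H](C)[C@@H](OC(C)=O)CC[C@@]2(C)O[C@@H]2[C@H]2OC(=O)C(COCc3ccc(OC)cc3)=C12 | intermediate
22 | glaucolide L | C=C(C)C(=O)O[C@H]1C[C@H](C)[C@@H](OC(C)=O)CC[C@@]2(C)O[C@@H]2[C@H]2OC(=O)C(CO)=C12 | target

**Step count and risks**
Total step count: 17. Longest linear sequence: 14 steps (steps 1–6 and 10–17, from (R)-linalool).

Steps most likely to fail:

Step 15. The bromonium ion may form on the other face of C5=C6, which would give the C5,C6-diastereomeric bromolactone and then a cis-oxirane, or HBr may be lost across C5–C6 during the closure. The fallback sets out from 18 and uses a dehydrative SN2′ lactonization (PdCl2(MeCN)2 as divalent palladium catalyst, THF, 0 °C, or camphorsulfonic acid). The carboxyl oxygen should add to C6 syn to the departing C4 hydroxyl with 1,3-chirality transfer from the linalool centre, giving (1S,6R,8S,10S,4E)-1-acetoxy-8-hydroxy-13-[(4-methoxybenzyl)oxy]germacra-4,7(11)-dien-12,6-olide F1. Epoxidation with mCPBA/NaHCO3 should then take the only electron-rich alkene from the face anti to C7 in the A(1,3)-minimised rotamer, and the route is rejoined at 20.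

Step 13. Facial selectivity at C8 may be low in the chromium-mediated addition, and the two C5 epimers may behave differently. The fallback sets out from 17 as the C8 epimer mixture. Dess–Martin oxidation gives the C8 ketone, (1S,4R,10S)-1-acetoxy-4-hydroxy-13-[(4-methoxybenzyl)oxy]-8-oxogermacr-7(11)-en-12,5-olide F2. Reduction with (R)-2-methyl-CBS-oxazaborolidine and catecholborane at −78 °C (alkenyl C7 as the large group) should set C8 by reagent control, and the route is rejoined at 17 as the 8S alcohol.

Step 10. Lewis-acid-promoted addition to the hindered, chelating α-hydroxy aldehyde may be slow, with competing protodesilylation of 12 or α-ketol shift of 7. The fallback sets out from 11 and 7: the dianion of 11 (NaH, then n-BuLi, THF, −20 °C) is added to 7 at −78 °C to give 13 directly, followed by the same thermolysis in toluene. No compound outside the list is formed (F0), and the route is rejoined at 14.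

**Further compounds**
F1 | step 15 | (1S,6R,8S,10S,4E)-1-acetoxy-8-hydroxy-13-[(4-methoxybenzyl)oxy]germacra-4,7(11)-dien-12,6-olide | O[C@H]1C[C@H](C)[C@@H](OC(C)=O)CC/C(C)=C/[C@H]2OC(=O)C(COCc3ccc(OC)cc3)=C12
F2 | step 13 | (1S,4R,10S)-1-acetoxy-4-hydroxy-13-[(4-methoxybenzyl)oxy]-8-oxogermacr-7(11)-en-12,5-olide (C5 epimers) | O=C1C[C@H](C)[C@@H](OC(C)=O)CC[C@@](C)(O)C2CC1=C(COCc1ccc(OC)cc1)C(=O)O2
F0 | step 10 | none | none
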